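**Plan**

Retrosynthesis: remove the TBS ether and the 2-(trimethylsilyl)ethyl ester. Trace C6'-CHO back to a C6'-styryl group. Open ring B at C1'-C6' and at C6'-C(styryl). Then cut the O-CH2 bond to ring A, the C1-CO2H bond and the carbinol-isobutyl bond.
Enabling feature: in ring B the ether carbon C1' sits between C2'-OH and C6'-CHO, with CH3 on C4'. A 6-(aryloxymethyl)-4-methyl-2-pyranone maps onto this pattern: C6 with O1 becomes C2'-OH, C5, C4(CH3) and C3 become C3', C4' and C5', C2 becomes C6', and the exocyclic OCH2 carbon becomes C1'.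
Forward order: ring A is bought as an arene and receives its side chain and carboxyl group. It is joined to the pyranone by SN2 at a primary carbon. Ring B is then built as the only ring-forming event, followed by alkene cleavage and desilylation.
Stereochemistry: the single (S) carbinol centre comes from a catalyst-controlled CBS reduction of the aryl isobutyl ketone. It travels as its TBS ether until the last step.

Key step: step 12

Locants: ring A has C1 (CO2H), C2 (OMe), C3 (carbinol side chain) and C6 (O-aryl). Ring B has C1' (ether carbon), C2' (OH), C4' (CH3) and C6' (CHO).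
Assumption: the styryl unit is drawn as (E) throughout. Partial loss of this geometry during Grignard formation would not matter, because the double bond is cleaved in step 13.

**Route**

Step 1
Reactants: 1 4-hydroxy-2-methoxybenzaldehyde
Product: 2 2-methoxy-4-(methoxymethoxy)benzaldehyde
Conditions: MOMCl, iPr2NEt, CH2Cl2, 0 °C to rt
Reagents that add atoms: chloromethyl methyl ether, COCCl
Why: O-alkylation of the acidic para-formyl phenol (Williamson-type acetal protection) gives a MOM ether that tolerates Grignard, borane and butyllithium reagents and later acts as an ortho-directing group.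

Step 2
Reactants: 2 2-methoxy-4-(methoxymethoxy)benzaldehyde; 3 isobutylmagnesium bromide
Product: 4 racemic 1-[2-methoxy-4-(methoxymethoxy)phenyl]-3-methylbutan-1-ol
Conditions: THF, -78 to 0 °C; aq NH4Cl
Reagents that add atoms: none
Why: Grignard 1,2-addition to a non-enolisable aromatic aldehyde installs the isobutyl chain, and the configuration formed here is erased in the next step.

Step 3
Reactants: 4 racemic 1-[2-methoxy-4-(methoxymethoxy)phenyl]-3-methylbutan-1-ol
Product: 5 1-[2-methoxy-4-(methoxymethoxy)phenyl]-3-methylbutan-1-one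
Conditions: Dess-Martin periodinane, CH2Cl2, rt
Reagents that add atoms: none
Why: Dess-Martin oxidation of a secondary benzylic alcohol runs under nearly neutral conditions that leave the aryl MOM acetal intact.

Step 4
Reactants: 5 1-[2-methoxy-4-(methoxymethoxy)phenyl]-3-methylbutan-1-one
Product: 6 (S)-1-[2-methoxy-4-(methoxymethoxy)phenyl]-3-methylbutan-1-ol
Conditions: (R)-2-methyl-CBS-oxazaborolidine [(3aR)-1-methyl-3,3-diphenyltetrahydro-1H,3H-pyrrolo[1,2-c][1,3,2]oxazaborole] (10 mol %), BH3·SMe2, THF, -20 °C; MeOH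
Reagents that add atoms: none
Why: In the Corey-Bakshi-Shibata reduction the ketone binds to the catalyst boron with the large ortho-substituted aryl group pointing away from the catalyst, so the coordinated borane delivers hydride to the Re face and the (R) catalyst should give the (S) carbinol, as it does with aryl alkyl ketones in general.

Step 5
Reactants: 6 (S)-1-[2-methoxy-4-(methoxymethoxy)phenyl]-3-methylbutan-1-ol
Product: 7 tert-butyl{(S)-1-[2-methoxy-4-(methoxymethoxy)phenyl]-3-methylbutoxy}dimethylsilane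
Conditions: TBSCl, imidazole, DMF, rt to 40 °C
Reagents that add atoms: tert-butyldimethylsilyl chloride, CC(C)(C)[Si](C)(C)Cl
Why: Imidazole-promoted silylation of a secondary alcohol forms only an O-Si bond, so the stereocentre is untouched and the alcohol is masked against butyllithium, base and organometallic reagents.

Step 6
Reactants: 7 tert-butyl{(S)-1-[2-methoxy-4-(methoxymethoxy)phenyl]-3-methylbutoxy}dimethylsilane
Product: 9 3-[(S)-1-(tert-butyldimethylsilyloxy)-3-methylbutyl]-2-methoxy-6-(methoxymethoxy)benzoic acid, via aryllithium 8 (not isolated)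
Conditions: n-BuLi, TMEDA, THF, 0 °C; CO2, -78 °C to rt; cold dilute HCl to pH 3-4
Reagents that add atoms: carbon dioxide, O=C=O
Why: In this directed ortho-metalation the ring C-H between OMe and OMOM is the most acidic site and the only one coordinated from both sides, so lithiation and carboxylation place the carboxyl carbon at C1 of ring A.

Step 7
Reactants: 9 3-[(S)-1-(tert-butyldimethylsilyloxy)-3-methylbutyl]-2-methoxy-6-(methoxymethoxy)benzoic acid; 10 2-(trimethylsilyl)ethanol
Product: 11 2-(trimethylsilyl)ethyl 3-[(S)-1-(tert-butyldimethylsilyloxy)-3-methylbutyl]-2-methoxy-6-(methoxymethoxy)benzoate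
Conditions: PPh3, DIAD, THF, 0 °C to rt
Reagents that add atoms: none
Why: In the Mitsunobu esterification the carboxylate acts as nucleophile on the activated primary alcohol, so the shielding of the di-ortho-substituted acyl carbon, which hampers acyl-transfer esterifications, plays no role.

Step 8
Reactants: 11 2-(trimethylsilyl)ethyl 3-[(S)-1-(tert-butyldimethylsilyloxy)-3-methylbutyl]-2-methoxy-6-(methoxymethoxy)benzoate
Product: 13 2-(trimethylsilyl)ethyl 3-[(S)-1-(tert-butyldimethylsilyloxy)-3-methylbutyl]-6-hydroxy-2-methoxybenzoate, via aryl trimethylsilyl ether 12 (not isolated)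
Conditions: TMSOTf, 2,2'-bipyridyl, CH2Cl2, 0 °C to rt; H2O
Reagents that add atoms: none
Why: Silyl triflate/2,2'-bipyridyl cleavage turns an aromatic MOM ether into the labile aryl trimethylsilyl ether without any protic acid and water then frees the phenol, so the acid-sensitive benzylic TBS ether and the silylethyl ester should survive.

Step 9
Reactants: 14 4,6-dimethyl-2H-pyran-2-one
Product: 15 6-(bromomethyl)-4-methyl-2H-pyran-2-one
Conditions: NBS (1 equiv), AIBN (cat.), PhCF3, reflux
Reagents that add atoms: N-bromosuccinimide, O=C1CCC(=O)N1Br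
Why: In this Wohl-Ziegler bromination the radical from the C6 methyl group is delocalised over C5 and C3 of the whole dienyl ester, whereas the radical from the C4 methyl group is only cross-conjugated and sits on the electron-poor beta carbon, so the electrophilic bromine atom should select the C6 methyl group, as it does in other 6-methyl-2-pyranones.

Step 10
Reactants: 13 2-(trimethylsilyl)ethyl 3-[(S)-1-(tert-butyldimethylsilyloxy)-3-methylbutyl]-6-hydroxy-2-methoxybenzoate; 15 6-(bromomethyl)-4-methyl-2H-pyran-2-one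
Product: 16 2-(trimethylsilyl)ethyl 3-[(S)-1-(tert-butyldimethylsilyloxy)-3-methylbutyl]-2-methoxy-6-[(4-methyl-2-oxo-2H-pyran-6-yl)methoxy]benzoate
Conditions: K2CO3, DMF, rt
Reagents that add atoms: none
Why: Williamson ether synthesis by SN2 at a primary, allylically activated bromide forms the future hindered diaryl ether C-O bond while its carbon is still unhindered, and the mild carbonate base spares the pyranone.

Step 11
Reactants: 17 (E)-(2-bromovinyl)benzene
Product: 18 (E)-styrylmagnesium bromide (THF solution, titrated and used directly)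
Conditions: Mg turnings (activated with a crystal of I2), THF, 35 °C
Reagents that add atoms: magnesium, [Mg]
Why: Grignard formation by insertion of magnesium into an alkenyl C-Br bond is standard for beta-bromostyrene in THF.

Step 12
Reactants: 16 2-(trimethylsilyl)ethyl 3-[(S)-1-(tert-butyldimethylsilyloxy)-3-methylbutyl]-2-methoxy-6-[(4-methyl-2-oxo-2H-pyran-6-yl)methoxy]benzoate; 18 (E)-styrylmagnesium bromide
Product: 21 2-(trimethylsilyl)ethyl 3-[(S)-1-(tert-butyldimethylsilyloxy)-3-methylbutyl]-6-[2-hydroxy-4-methyl-6-((E)-styryl)phenoxy]-2-methoxybenzoate, via pyranol adduct 19 (not isolated), via enedione 20 (not isolated)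
Conditions: anhydrous CeCl3 (1.5 equiv) and 18 (1.4 equiv), THF, -78 °C, 1 h; add 16, -78 °C; aq NH4Cl; crude 20, DBU, THF, 23 to 50 °C
Reagents that add atoms: none
Why: Proposed new method: the weakly basic, oxophilic styrylcerium reagent adds 1,2 to the lactone carbonyl C2 of 16, the alkoxide of 19 expels the ring oxygen as a vinylogous enolate whose delocalised charge shields the new ketone from a second addition, and the NH4Cl quench delivers the (Z)-enedione 20. With DBU the enolate at the ArO-CH2 carbon attacks the styryl ketone (bond C1'-C6') in a 6-(enolendo)-exo-trig aldol closure, E1cB loss of water gives a cyclohexa-2,4-dienone, and its tautomerisation makes ring B aromatic with the former pyranone ring oxygen as C2'-OH. The closest known reaction types are Grignard addition to 2-pyranones with isolation of 2-substituted pyrylium salts and the base-induced conversion of 2-methylpyrylium salts into phenols through the same kind of enedione, but the sequence has not been run on an aryloxymethyl pyranone. No stereocentre is formed, and the (S) silyloxy centre on ring A is remote from every reacting atom and has no acidic hydrogen under these conditions. Attack at C2 rather than at the acidic OCH2 hydrogens, at the conjugate positions C4 and C6 or at the benzoate is secured by the cerium reagent at -78 °C, by the carbon substituents on C4 and C6 and by the two ortho groups flanking the ester. The aldol can go only one way because the styryl ketone has no alpha hydrogen and the more acidic CH2 at the future C3' could close only a four-membered ring, the cis geometry needed for closure is inherited from the heterocycle, and any (E) isomer returns through the common dienolate and is drained by the irreversible aromatisation.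

Step 13
Reactants: 21 2-(trimethylsilyl)ethyl 3-[(S)-1-(tert-butyldimethylsilyloxy)-3-methylbutyl]-6-[2-hydroxy-4-methyl-6-((E)-styryl)phenoxy]-2-methoxybenzoate
Product: 23 2-(trimethylsilyl)ethyl 3-[(S)-1-(tert-butyldimethylsilyloxy)-3-methylbutyl]-6-(2-formyl-6-hydroxy-4-methylphenoxy)-2-methoxybenzoate, via ozonide 22 (not isolated)
Conditions: O3 (about 1 equiv, added as a cold saturated CH2Cl2 solution), CH2Cl2, -78 °C; PPh3, -78 °C to rt
Reagents that add atoms: ozone, [O-][O+]=O
Why: Ozonolysis with reductive work-up cleaves the electron-rich stilbene-type alkene much faster than it attacks an arene, as in the cleavage of propenylphenols to hydroxybenzaldehydes, and it avoids periodate, which is known to oxidise 2-alkoxyphenols.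

Step 14
Reactants: 23 2-(trimethylsilyl)ethyl 3-[(S)-1-(tert-butyldimethylsilyloxy)-3-methylbutyl]-6-(2-formyl-6-hydroxy-4-methylphenoxy)-2-methoxybenzoate
Product: 24 tenellic acid B, 6-(2-formyl-6-hydroxy-4-methylphenoxy)-3-[(S)-1-hydroxy-3-methylbutyl]-2-methoxybenzoic acid
Conditions: Bu4NF (4 equiv), THF, 0 °C to rt; cold dilute HCl to pH 3-4
Reagents that add atoms: none
Why: In this fluoride-mediated global desilylation the TBS ether is cleaved at the Si-O bond and the 2-(trimethylsilyl)ethyl ester fragments by beta-elimination to the carboxylate, so both groups fall in one non-acidic operation that cannot ionise or epimerise the benzylic (S) carbinol.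

**Compound list**

1 | 4-hydroxy-2-methoxybenzaldehyde | COc1cc(O)ccc1C=O | starting material
2 | 2-methoxy-4-(methoxymethoxy)benzaldehyde | COCOc1ccc(C=O)c(OC)c1 | intermediate
3 | isobutylmagnesium bromide | CC(C)C[Mg]Br | starting material
4 | racemic 1-[2-methoxy-4-(methoxymethoxy)phenyl]-3-methylbutan-1-ol | COCOc1ccc(C(O)CC(C)C)c(OC)c1 | intermediate
5 | 1-[2-methoxy-4-(methoxymethoxy)phenyl]-3-methylbutan-1-one | COCOc1ccc(C(=O)CC(C)C)c(OC)c1 | intermediate
6 | (S)-1-[2-methoxy-4-(methoxymethoxy)phenyl]-3-methylbutan-1-ol | COCOc1ccc([C@@H](O)CC(C)C)c(OC)c1 | intermediate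
7 | tert-butyl{(S)-1-[2-methoxy-4-(methoxymethoxy)phenyl]-3-methylbutoxy}dimethylsilane | COCOc1ccc([C@@H](O[Si](C)(C)C(C)(C)C)CC(C)C)c(OC)c1 | intermediate
8 | {3-[(S)-1-(tert-butyldimethylsilyloxy)-3-methylbutyl]-2-methoxy-6-(methoxymethoxy)phenyl}lithium | [Li]c1c(OC)c([C@@H](O[Si](C)(C)C(C)(C)C)CC(C)C)ccc1OCOC | intermediate (not isolated)
9 | 3-[(S)-1-(tert-butyldimethylsilyloxy)-3-methylbutyl]-2-methoxy-6-(methoxymethoxy)benzoic acid | OC(=O)c1c(OC)c([C@@H](O[Si](C)(C)C(C)(C)C)CC(C)C)ccc1OCOC | intermediate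
10 | 2-(trimethylsilyl)ethanol | C[Si](C)(C)CCO | starting material
11 | 2-(trimethylsilyl)ethyl 3-[(S)-1-(tert-butyldimethylsilyloxy)-3-methylbutyl]-2-methoxy-6-(methoxymethoxy)benzoate | C[Si](C)(C)CCOC(=O)c1c(OC)c([C@@H](O[Si](C)(C)C(C)(C)C)CC(C)C)ccc1OCOC | intermediate
12 | 2-(trimethylsilyl)ethyl 3-[(S)-1-(tert-butyldimethylsilyloxy)-3-methylbutyl]-2-methoxy-6-(trimethylsilyloxy)benzoate | C[Si](C)(C)CCOC(=O)c1c(OC)c([C@@H](O[Si](C)(C)C(C)(C)C)CC(C)C)ccc1O[Si](C)(C)C | intermediate (not isolated)
13 | 2-(trimethylsilyl)ethyl 3-[(S)-1-(tert-butyldimethylsilyloxy)-3-methylbutyl]-6-hydroxy-2-methoxybenzoate | C[Si](C)(C)CCOC(=O)c1c(OC)c([C@@H](O[Si](C)(C)C(C)(C)C)CC(C)C)ccc1O | intermediate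
14 | 4,6-dimethyl-2H-pyran-2-one | Cc1cc(C)oc(=O)c1 | starting material
15 | 6-(bromomethyl)-4-methyl-2H-pyran-2-one | BrCc1cc(C)cc(=O)o1 | intermediate
16 | 2-(trimethylsilyl)ethyl 3-[(S)-1-(tert-butyldimethylsilyloxy)-3-methylbutyl]-2-methoxy-6-[(4-methyl-2-oxo-2H-pyran-6-yl)methoxy]benzoate | C[Si](C)(C)CCOC(=O)c1c(OC)c([C@@H](O[Si](C)(C)C(C)(C)C)CC(C)C)ccc1OCc2cc(C)cc(=O)o2 | intermediate
17 | (E)-(2-bromovinyl)benzene, (E)-beta-bromostyrene | Br/C=C/c1ccccc1 | starting material
18 | (E)-styrylmagnesium bromide | Br[Mg]/C=C/c1ccccc1 | intermediate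
19 | 2-(trimethylsilyl)ethyl 3-[(S)-1-(tert-butyldimethylsilyloxy)-3-methylbutyl]-6-{[2-hydroxy-4-methyl-2-((E)-styryl)-2H-pyran-6-yl]methoxy}-2-methoxybenzoate (present as its metal alkoxide, both epimers at the pyran C2) | C[Si](C)(C)CCOC(=O)c1c(OC)c([C@@H](O[Si](C)(C)C(C)(C)C)CC(C)C)ccc1OCC2=CC(C)=CC(O)(/C=C/c3ccccc3)O2 | intermediate (not isolated)
20 | 2-(trimethylsilyl)ethyl 3-[(S)-1-(tert-butyldimethylsilyloxy)-3-methylbutyl]-2-methoxy-6-{[(4Z,7E)-4-methyl-2,6-dioxo-8-phenylocta-4,7-dien-1-yl]oxy}benzoate | C[Si](C)(C)CCOC(=O)c1c(OC)c([C@@H](O[Si](C)(C)C(C)(C)C)CC(C)C)ccc1OCC(=O)C/C(C)=C\C(=O)/C=C/c2ccccc2 | intermediate (not isolated)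
21 | 2-(trimethylsilyl)ethyl 3-[(S)-1-(tert-butyldimethylsilyloxy)-3-methylbutyl]-6-[2-hydroxy-4-methyl-6-((E)-styryl)phenoxy]-2-methoxybenzoate | C[Si](C)(C)CCOC(=O)c1c(OC)c([C@@H](O[Si](C)(C)C(C)(C)C)CC(C)C)ccc1Oc2c(O)cc(C)cc2/C=C/c3ccccc3 | intermediate
22 | 2-(trimethylsilyl)ethyl 3-[(S)-1-(tert-butyldimethylsilyloxy)-3-methylbutyl]-6-[2-hydroxy-4-methyl-6-(5-phenyl-1,2,4-trioxolan-3-yl)phenoxy]-2-methoxybenzoate | C[Si](C)(C)CCOC(=O)c1c(OC)c([C@@H](O[Si](C)(C)C(C)(C)C)CC(C)C)ccc1Oc2c(O)cc(C)cc2C3OOC(c4ccccc4)O3 | intermediate (not isolated)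
23 | 2-(trimethylsilyl)ethyl 3-[(S)-1-(tert-butyldimethylsilyloxy)-3-methylbutyl]-6-(2-formyl-6-hydroxy-4-methylphenoxy)-2-methoxybenzoate | C[Si](C)(C)CCOC(=O)c1c(OC)c([C@@H](O[Si](C)(C)C(C)(C)C)CC(C)C)ccc1Oc2c(O)cc(C)cc2C=O | intermediate
24 | tenellic acid B, 6-(2-formyl-6-hydroxy-4-methylphenoxy)-3-[(S)-1-hydroxy-3-methylbutyl]-2-methoxybenzoic acid | COc1c([C@@H](O)CC(C)C)ccc(Oc2c(O)cc(C)cc2C=O)c1C(=O)O | target

**Step count**

Total: 14 steps. Longest linear sequence: 12 steps (steps 1-8, 10, 12, 13, 14).

**Steps most likely to fail**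

1. Step 12.
Risk: the reagent may deprotonate the acidic OCH2 group instead of adding. It may also add in conjugate fashion or add twice. The aldol may stall at the stabilised dienolate.
Fallback: form the diaryl ether by nucleophilic aromatic substitution instead of building ring B. This known chemistry sets out from phenol 13 and comes back at aldehyde 23. Commercial 2-fluoro-5-methylphenol is protected (MOMCl, iPr2NEt) as 1-fluoro-2-(methoxymethoxy)-4-methylbenzene F1. This is lithiated next to fluorine (s-BuLi, THF, -78 °C) to [2-fluoro-3-(methoxymethoxy)-5-methylphenyl]lithium F2, since the only other activated site is squeezed between OMOM and CH3. Formylation with DMF gives 2-fluoro-3-(methoxymethoxy)-5-methylbenzaldehyde F3. The phenoxide of 13 displaces the aldehyde-activated fluoride (K2CO3, DMF, 90 °C, with fluoride leaving as sparingly soluble KF) to give the MOM-protected diaryl ether F4. The TMSOTf/2,2'-bipyridyl protocol of step 8 then takes this compound through the aryl trimethylsilyl ether F5 to 23.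

2. Step 9.
Risk: hydrogen abstraction may occur at the wrong methyl group. Ionic bromination of the ring at C3 or double bromination may compete.
Fallback: assemble the pyranone on the phenol so that the position of the OCH2 group is fixed by construction. The sequence sets out from 13, comes back at 16, and replaces steps 9 and 10. Alkylation of 13 with propargyl bromide (K2CO3, DMF) gives the propargyl ether F6. Hydroiodination of methyl but-2-ynoate (NaI, AcOH, heat) gives methyl (Z)-3-iodobut-2-enoate F7. Sonogashira coupling of the two (PdCl2(PPh3)2, CuI, Et3N) gives the methyl (Z)-enynoate F8. LiOH (THF/H2O) hydrolyses only the unhindered methyl ester to the (Z)-enynoic acid F9. ZnBr2 (cat., THF) then closes it by 6-endo-dig lactonisation to 16.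

3. Step 13.
Risk: ozone may over-oxidise the electron-rich free phenol ring in competition with alkene cleavage.
Fallback: mask the phenol and cleave the alkene in two separate oxidations. The sequence sets out from 21 and comes back at 24. Silylation of the C2'-OH (TBSCl, imidazole, DMF) gives the aryl TBS ether F10. Upjohn dihydroxylation (OsO4 cat., NMO, acetone/H2O) gives the diol F11 as a mixture of diastereomers. Glycol cleavage (NaIO4, THF/H2O) gives the silyl-protected aldehyde F12. Bu4NF under the conditions of step 14 removes all three silicon groups to give 24.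

**Further compounds**

F1 | step 12 | 1-fluoro-2-(methoxymethoxy)-4-methylbenzene | COCOc1cc(C)ccc1F
F2 | step 12 | [2-fluoro-3-(methoxymethoxy)-5-methylphenyl]lithium | [Li]c1cc(C)cc(OCOC)c1F
F3 | step 12 | 2-fluoro-3-(methoxymethoxy)-5-methylbenzaldehyde | COCOc1cc(C)cc(C=O)c1F
F4 | step 12 | 2-(trimethylsilyl)ethyl 3-[(S)-1-(tert-butyldimethylsilyloxy)-3-methylbutyl]-6-[2-formyl-6-(methoxymethoxy)-4-methylphenoxy]-2-methoxybenzoate | C[Si](C)(C)CCOC(=O)c1c(OC)c([C@@H](O[Si](C)(C)C(C)(C)C)CC(C)C)ccc1Oc2c(OCOC)cc(C)cc2C=O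
F5 | step 12 | 2-(trimethylsilyl)ethyl 3-[(S)-1-(tert-butyldimethylsilyloxy)-3-methylbutyl]-6-[2-formyl-4-methyl-6-(trimethylsilyloxy)phenoxy]-2-methoxybenzoate | C[Si](C)(C)CCOC(=O)c1c(OC)c([C@@H](O[Si](C)(C)C(C)(C)C)CC(C)C)ccc1Oc2c(O[Si](C)(C)C)cc(C)cc2C=O
F6 | step 9 | 2-(trimethylsilyl)ethyl 3-[(S)-1-(tert-butyldimethylsilyloxy)-3-methylbutyl]-2-methoxy-6-(prop-2-yn-1-yloxy)benzoate | C[Si](C)(C)CCOC(=O)c1c(OC)c([C@@H](O[Si](C)(C)C(C)(C)C)CC(C)C)ccc1OCC#C
F7 | step 9 | methyl (Z)-3-iodobut-2-enoate | C/C(I)=C/C(=O)OC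
F8 | step 9 | 2-(trimethylsilyl)ethyl 3-[(S)-1-(tert-butyldimethylsilyloxy)-3-methylbutyl]-2-methoxy-6-{[(Z)-6-methoxy-4-methyl-6-oxohex-4-en-2-yn-1-yl]oxy}benzoate | C[Si](C)(C)CCOC(=O)c1c(OC)c([C@@H](O[Si](C)(C)C(C)(C)C)CC(C)C)ccc1OCC#C/C(C)=C\C(=O)OC
F9 | step 9 | (Z)-6-{4-[(S)-1-(tert-butyldimethylsilyloxy)-3-methylbutyl]-3-methoxy-2-[2-(trimethylsilyl)ethoxycarbonyl]phenoxy}-3-methylhex-2-en-4-ynoic acid | C[Si](C)(C)CCOC(=O)c1c(OC)c([C@@H](O[Si](C)(C)C(C)(C)C)CC(C)C)ccc1OCC#C/C(C)=C\C(=O)O
F10 | step 13 | 2-(trimethylsilyl)ethyl 3-[(S)-1-(tert-butyldimethylsilyloxy)-3-methylbutyl]-6-[2-(tert-butyldimethylsilyloxy)-4-methyl-6-((E)-styryl)phenoxy]-2-methoxybenzoate | C[Si](C)(C)CCOC(=O)c1c(OC)c([C@@H](O[Si](C)(C)C(C)(C)C)CC(C)C)ccc1Oc2c(O[Si](C)(C)C(C)(C)C)cc(C)cc2/C=C/c3ccccc3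
F11 | step 13 | 2-(trimethylsilyl)ethyl 3-[(S)-1-(tert-butyldimethylsilyloxy)-3-methylbutyl]-6-[2-(tert-butyldimethylsilyloxy)-6-(1,2-dihydroxy-2-phenylethyl)-4-methylphenoxy]-2-methoxybenzoate (diastereomer mixture at the diol carbons) | C[Si](C)(C)CCOC(=O)c1c(OC)c([C@@H](O[Si](C)(C)C(C)(C)C)CC(C)C)ccc1Oc2c(O[Si](C)(C)C(C)(C)C)cc(C)cc2C(O)C(O)c3ccccc3
F12 | step 13 | 2-(trimethylsilyl)ethyl 3-[(S)-1-(tert-butyldimethylsilyloxy)-3-methylbutyl]-6-[2-(tert-butyldimethylsilyloxy)-6-formyl-4-methylphenoxy]-2-methoxybenzoate | C[Si](C)(C)CCOC(=O)c1c(OC)c([C@@H](O[Si](C)(C)C(C)(C)C)CC(C)C)ccc1Oc2c(O[Si](C)(C)C(C)(C)C)cc(C)cc2C=O
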